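In the south run, charged at 0.38 M, ring read 22 % at 1.33 h and 22 % at 3.00 h, while substrate fell from 38 % to 16 %.

| flask | substrate | remark | time |
|---|---|---|---|
| north | 0.17 M | run made earlier |  |
| south | 0.38 M | run made earlier |  |
| flask | 0.25 M |  | 4.0 h |

| run | time / h | ring / % | substrate / % |
|---|---|---|---|
| north | 0.417 | 9 | 78 |
| north | 1.00 | 18 | 61 |
| north | 2.00 | 26 | 36 |
| north | 3.00 | 30 | 21 |
| south | 0.250 | 6 | 80 |
| south | 0.667 | 11 | 64 |
| south | 1.33 | 22 | 38 |
| south | 3.00 | 22 | 16 |

(standard deviation of a reading: 2 percentage points)

- the ring in the flask at 4.0 h, as a percentage of the substrate charged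
- the substrate in the flask at 4.0 h, as a percentage of the substrate charged
- the open dimer in the flask at 4.0 h, as a percentage of the substrate charged

- in percentages every species weighs as the substrate in it: one open dimer or side product counts as two
- steps that have been proposed: 2 substrate -> open dimer; substrate -> ring; ring <-> isomer of the product; substrate + ring -> side product

My reckoning takes that flat stretch as a balance, a quasi-steady state. Let S be the substrate concentration, R the ring concentration, and k and k' the rate constants of two proposed steps. If substrate → ring makes ring at kS and substrate + ring → side product uses it at k'SR, then S cancels and the balance of these two steps stands at R = k/k', with no charge in it. You carry that level, the plateau molarity R\*, read from the south run as 0.0836 M, with the scatter of the reading in it. In your flask at 0.25 M that is 33.4 % of the charge, so I commit to ring below this at 4.0 h.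

The forecast gives ring 26 % (20 % to 32 %), substrate 12 % (8 % to 16 %) and open dimer 22 % (11 % to 34 %), holding that “the ring is draining, likely to the isomer”.

The flask gives ring 28.1 %, substrate 12.0 % and open dimer 26.8 %, each inside the forecast's range.

    2 substrate → open dimer (k = 1.70 × 10⁻⁴ /M/s)
    substrate → ring (k = 7.90 × 10⁻⁵ /s)
    ring ⇌ isomer of the product (K = 2.60, k = 6.20 × 10⁻⁶ /s)
    substrate + ring → side product (k = 6.50 × 10⁻⁴ /M/s)

Ring in the flask at 4.00 h is 0.0703 M, below R\*, and it is still made 1.32 times faster than it is used up, each step taken net. Read the same flask at 6.0 h: R\* again gives 33.4 % of the charge, and substrate is down to 4.64 %. Ring there stands at 28.7 %, which is 0.0717 M.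

The runs were generated by integration with made-up constants, and the scatter is random.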